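**Plan**
- Retrosynthesis: the thirteen O–methyl bonds are cut last. Ring C is then opened at its C3–C4 bond, the open chain is cut between the ketone carbon and the enoate methylene, and the two C–O bonds that tie the dimer and trimer phenols to a but-2-ynoate and a chloroacetamide follow. The diaryl ether bonds A–O–B, D–O–E and E–O–F go last.
- Enabling feature: ring C is a phloroglucinol-type ring whose C1 and C4 carry the ether oxygens to rings B and D and whose C3 and C5 carry hydroxyls. This is the oxygen pattern of a cyclised 3,5-dioxohexanoate, so ring C can stay an open keto enoate until late.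
- Forward, trimer side: rings F and E are joined (Chan–Lam), ring D is added (Ullmann), and the trimer phenol is alkylated to an aryloxyacetic Weinreb amide.
- Forward, dimer side and union: rings A and B are joined (Ullmann), the dimer phenol is added to methyl but-2-ynoate, the crotonate dienolate is acylated by the amide, ring C (the only ring made) is closed by Claisen condensation, and BBr3 frees all phenols.
- Every diaryl ether coupling pairs a 2,6-dioxygenated phenol with an aryl partner whose ortho positions are free. The two crowded aryl–O bonds of ring C arise as a vinyl ether and an alkyl aryl ether.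
- Stereochemistry: the target has no stereocentre. The only element to control is the E geometry of the enoate, set by a thermodynamically controlled oxa-Michael addition.

Key step: step 12

Assumption: the target is achiral and its diaryl ether axes rotate freely, so nothing beyond the enoate geometry of 18 and 21 needs control. Rings are lettered A (terminal 2,4,6-trioxygenated ring) to F (terminal 3,4,5-trioxygenated ring) along the chain.

**Route**

Step 1
Reactants: 1 4-bromo-2,6-dimethoxyphenol; 2 (3,4,5-trimethoxyphenyl)boronic acid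
Product: 3 5-bromo-1,3-dimethoxy-2-(3,4,5-trimethoxyphenoxy)benzene (EF bromide)
Conditions: Cu(OAc)2 (20 mol %), pyridine, 4 Å MS, CH2Cl2, O2 (1 atm), rt
Reagents that add atoms: none
Why: Chan–Lam oxidative C–O coupling accepts di-ortho-substituted phenols when the boronic acid has free ortho positions, leaves the aryl bromide untouched for step 4, and the para bromine blocks oxidative para coupling of the electron-rich phenol.

Step 2
Reactants: 4 3,4,5-trimethoxyphenol
Product: 5 1,2,3-trimethoxy-5-(methoxymethoxy)benzene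
Conditions: MOMCl, iPr2NEt, CH2Cl2, 0 °C → rt
Reagents that add atoms: chloromethyl methyl ether, COCCl
Why: Standard acetal protection of a phenol by O-alkylation, which also installs the directing group for the ortho-lithiation of step 3.

Step 3
Reactants: 5 1,2,3-trimethoxy-5-(methoxymethoxy)benzene
Product: 8 2,3,4-trimethoxy-6-(methoxymethoxy)phenol, via aryllithium 6 (not isolated), via dimethyl arylboronate 7 (not isolated)
Conditions: n-BuLi, TMEDA, THF, 0 °C; B(OMe)3, −78 °C → rt; AcOH, 30% H2O2, 0 °C → rt
Reagents that add atoms: hydrogen peroxide, OO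
Why: Directed ortho-metalation is regiodefined because the two free ring positions are equivalent and each lies between the OMOM and an OMe group, and borylation followed by peroxide oxidation (1,2-aryl shift from boron to oxygen) should give the phenol.

Step 4
Reactants: 8 2,3,4-trimethoxy-6-(methoxymethoxy)phenol; 3 EF bromide
Product: 9 1,2,3-trimethoxy-5-(methoxymethoxy)-4-[3,5-dimethoxy-4-(3,4,5-trimethoxyphenoxy)phenoxy]benzene (DEF MOM ether)
Conditions: CuI (10 mol %), picolinic acid (20 mol %), K3PO4, DMSO, 100 °C, argon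
Reagents that add atoms: none
Why: Ullmann-type diaryl ether synthesis with the CuI/picolinic acid system is suited to ortho,ortho'-disubstituted phenols, the bromide carries hydrogen at both ortho positions, and the MOM acetal is stable to base.

Step 5
Reactants: 9 DEF MOM ether
Product: 10 2-[3,5-dimethoxy-4-(3,4,5-trimethoxyphenoxy)phenoxy]-3,4,5-trimethoxyphenol (DEF phenol)
Conditions: conc. HCl (cat.), MeOH, 45 °C
Reagents that add atoms: none
Why: Acid-catalysed acetal methanolysis removes the MOM group while aryl methyl and diaryl ethers are inert, and methanol traps the oxocarbenium ion as dimethoxymethane so that the electron-rich rings are not alkylated.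

Step 6
Reactants: 10 DEF phenol; 11 2-chloro-N-methoxy-N-methylacetamide
Product: 12 2-{2-[3,5-dimethoxy-4-(3,4,5-trimethoxyphenoxy)phenoxy]-3,4,5-trimethoxyphenoxy}-N-methoxy-N-methylacetamide (DEF Weinreb amide)
Conditions: K2CO3, NaI (10 mol %), DMF, 60 °C
Reagents that add atoms: none
Why: Williamson ether synthesis on an α-chloro amide, an activated SN2 electrophile helped by in situ Finkelstein exchange, makes the alkyl aryl ether that becomes the C4–O bond of ring C and delivers the Weinreb amide directly.

Step 7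
Reactants: 1 4-bromo-2,6-dimethoxyphenol
Product: 13 2-(benzyloxy)-5-bromo-1,3-dimethoxybenzene
Conditions: BnBr, K2CO3, DMF, rt
Reagents that add atoms: benzyl bromide, BrCc1ccccc1
Why: Williamson benzylation masks the hindered phenol so that the bromide can act as the aryl partner in step 8 without self-coupling.

Step 8
Reactants: 14 2,4,6-trimethoxyphenol; 13 2-(benzyloxy)-5-bromo-1,3-dimethoxybenzene
Product: 15 2-(benzyloxy)-1,3-dimethoxy-5-(2,4,6-trimethoxyphenoxy)benzene (AB benzyl ether)
Conditions: CuI (10 mol %), picolinic acid (20 mol %), K3PO4, DMSO, 100 °C, argon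
Reagents that add atoms: none
Why: The same Ullmann-type coupling as in step 4 joins a di-ortho-methoxy phenol to a bromide with free ortho positions, and the benzyl ether is inert to the basic copper conditions.

Step 9
Reactants: 15 AB benzyl ether
Product: 16 2,6-dimethoxy-4-(2,4,6-trimethoxyphenoxy)phenol (AB phenol)
Conditions: H2 (1 atm), 10% Pd/C, EtOAc–MeOH, rt
Reagents that add atoms: none
Why: Catalytic hydrogenolysis cleaves only the benzylic C–O bond and leaves diaryl and aryl methyl ethers untouched.

Step 10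
Reactants: 16 AB phenol; 17 methyl but-2-ynoate
Product: 18 methyl (E)-3-[2,6-dimethoxy-4-(2,4,6-trimethoxyphenoxy)phenoxy]but-2-enoate (AB crotonate)
Conditions: K2CO3 (0.5 equiv), DMF, 60 °C
Reagents that add atoms: none
Why: Base-mediated oxa-Michael addition of the phenoxide to the alkynoate forms the crowded aryl–O bond (the future C1–O bond of ring C) without any aryl coupling, and the E isomer (ester cis to methyl) is the thermodynamic one and is expected under these equilibrating conditions.

Step 11
Reactants: 18 AB crotonate; 12 DEF Weinreb amide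
Product: 21 methyl (E)-3-[2,6-dimethoxy-4-(2,4,6-trimethoxyphenoxy)phenoxy]-6-{2-[3,5-dimethoxy-4-(3,4,5-trimethoxyphenoxy)phenoxy]-3,4,5-trimethoxyphenoxy}-5-oxohex-2-enoate, via lithium dienolate 19 (not isolated), via tetrahedral lithium alkoxide 20 (not isolated)
Conditions: LiN(iPr)2, THF, −78 °C; 12, −78 → −40 °C; AcOH, −78 °C
Reagents that add atoms: none
Why: In this vinylogous Claisen-type acylation the γ-methyl of the E crotonate is deprotonated with help of the cis ester, the 3-oxy dienolate reacts at its γ-carbon with the Weinreb amide, and the chelated tetrahedral adduct survives until the cold acidic quench, so the more acidic keto enoate never meets base.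

Step 12
Reactants: 21 keto enoate
Product: 24 2-{2-[3,5-dimethoxy-4-(3,4,5-trimethoxyphenoxy)phenoxy]-3,4,5-trimethoxyphenoxy}-5-[2,6-dimethoxy-4-(2,4,6-trimethoxyphenoxy)phenoxy]benzene-1,3-diol (hexamer diol), via dilithium dianion 22 (not isolated), via dilithium resorcinolate 23 (not isolated)
Conditions: LiN(SiMe3)2 (4 equiv), THF, −78 °C → rt, substrate added to the base; 1 M HCl work-up
Reagents that add atoms: none
Why: The first equivalent of LiN(SiMe3)2 removes a proton from chain C4 (between the ketone and the enol-ether carbon) and a second removes one from C6, which is acidified by the ketone and the aryloxy oxygen; this C6 carbanion adds to the ester carbon C1, methoxide leaves, and the cyclohexadienone tautomerises and is deprotonated to the dilithium resorcinolate, an irreversible aromatic sink. The closest known reaction type is the Dieckmann-type intramolecular Claisen condensation of 5-oxohexanoate and 3,5-dioxohexanoate esters to cyclohexane-1,3-diones and phloroglucinols. Ring C closes by a 6-(enolendo)-exo-trig attack that forms its C3–C4 bond (chain C1 becomes ring C3, chain C6 becomes ring C4). No stereocentre is formed; the E enoate holds the ester and the ketone arm cis, and the delocalised monoanion lets any Z isomer equilibrate. The selectivity needed is C- over O-acylation, since the latter would give a 2-pyranone: adding the substrate to excess base at low temperature puts the reactive charge on C6 while the enolate oxygen stays lithium-bound, the hindered amide base does not add to the aryloxy enoate, and aromatisation drains the carbon pathway.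

Step 13
Reactants: 24 hexamer diol
Product: 25 CNP0175585.0 (pentadecahydroxy hexamer)
Conditions: BBr3 (20 equiv), CH2Cl2, −78 °C → rt, argon; H2O, 0 °C
Reagents that add atoms: none
Why: In this Lewis-acid ether cleavage each methoxy oxygen binds boron and bromide attacks the methyl carbon (SN2), whereas the diaryl ether bonds offer no sp3 carbon and should remain, and the two free hydroxyls of ring C only form borate esters that hydrolyse on work-up.

**Compound list**

1 | 4-bromo-2,6-dimethoxyphenol | COc1cc(Br)cc(OC)c1O | starting material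
2 | (3,4,5-trimethoxyphenyl)boronic acid | COc1cc(B(O)O)cc(OC)c1OC | starting material
3 | 5-bromo-1,3-dimethoxy-2-(3,4,5-trimethoxyphenoxy)benzene (EF bromide) | COc1cc(Br)cc(OC)c1Oc1cc(OC)c(OC)c(OC)c1 | intermediate
4 | 3,4,5-trimethoxyphenol | COc1cc(O)cc(OC)c1OC | starting material
5 | 1,2,3-trimethoxy-5-(methoxymethoxy)benzene | COCOc1cc(OC)c(OC)c(OC)c1 | intermediate
6 | [2,3,4-trimethoxy-6-(methoxymethoxy)phenyl]lithium | [Li]c1c(OCOC)cc(OC)c(OC)c1OC | intermediate (not isolated)
7 | dimethyl [2,3,4-trimethoxy-6-(methoxymethoxy)phenyl]boronate | COB(OC)c1c(OCOC)cc(OC)c(OC)c1OC | intermediate (not isolated)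
8 | 2,3,4-trimethoxy-6-(methoxymethoxy)phenol | COCOc1cc(OC)c(OC)c(OC)c1O | intermediate
9 | 1,2,3-trimethoxy-5-(methoxymethoxy)-4-[3,5-dimethoxy-4-(3,4,5-trimethoxyphenoxy)phenoxy]benzene (DEF MOM ether) | COCOc1cc(OC)c(OC)c(OC)c1Oc1cc(OC)c(Oc2cc(OC)c(OC)c(OC)c2)c(OC)c1 | intermediate
10 | 2-[3,5-dimethoxy-4-(3,4,5-trimethoxyphenoxy)phenoxy]-3,4,5-trimethoxyphenol (DEF phenol) | Oc1cc(OC)c(OC)c(OC)c1Oc1cc(OC)c(Oc2cc(OC)c(OC)c(OC)c2)c(OC)c1 | intermediate
11 | 2-chloro-N-methoxy-N-methylacetamide | CON(C)C(=O)CCl | starting material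
12 | 2-{2-[3,5-dimethoxy-4-(3,4,5-trimethoxyphenoxy)phenoxy]-3,4,5-trimethoxyphenoxy}-N-methoxy-N-methylacetamide (DEF Weinreb amide) | CON(C)C(=O)COc1cc(OC)c(OC)c(OC)c1Oc1cc(OC)c(Oc2cc(OC)c(OC)c(OC)c2)c(OC)c1 | intermediate
13 | 2-(benzyloxy)-5-bromo-1,3-dimethoxybenzene | COc1cc(Br)cc(OC)c1OCc1ccccc1 | intermediate
14 | 2,4,6-trimethoxyphenol | COc1cc(OC)c(O)c(OC)c1 | starting material
15 | 2-(benzyloxy)-1,3-dimethoxy-5-(2,4,6-trimethoxyphenoxy)benzene (AB benzyl ether) | COc1cc(OC)c(Oc2cc(OC)c(OCc3ccccc3)c(OC)c2)c(OC)c1 | intermediate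
16 | 2,6-dimethoxy-4-(2,4,6-trimethoxyphenoxy)phenol (AB phenol) | COc1cc(OC)c(Oc2cc(OC)c(O)c(OC)c2)c(OC)c1 | intermediate
17 | methyl but-2-ynoate | CC#CC(=O)OC | starting material
18 | methyl (E)-3-[2,6-dimethoxy-4-(2,4,6-trimethoxyphenoxy)phenoxy]but-2-enoate (AB crotonate) | COC(=O)/C=C(/Oc1c(OC)cc(Oc2c(OC)cc(OC)cc2OC)cc1OC)C | intermediate
19 | lithium dienolate of 18 (lithium 1-methoxy-3-aryloxybuta-1,3-dien-1-olate, enolate geometry not defined) | [Li]OC(OC)=CC(=C)Oc1c(OC)cc(Oc2c(OC)cc(OC)cc2OC)cc1OC | intermediate (not isolated)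
20 | tetrahedral lithium alkoxide from addition of 19 to 12 (C5 bears OLi and N(OMe)Me; racemic) | COC(=O)/C=C(/Oc1c(OC)cc(Oc2c(OC)cc(OC)cc2OC)cc1OC)CC(O[Li])(N(C)OC)COc1cc(OC)c(OC)c(OC)c1Oc1cc(OC)c(Oc2cc(OC)c(OC)c(OC)c2)c(OC)c1 | intermediate (not isolated)
21 | methyl (E)-3-[2,6-dimethoxy-4-(2,4,6-trimethoxyphenoxy)phenoxy]-6-{2-[3,5-dimethoxy-4-(3,4,5-trimethoxyphenoxy)phenoxy]-3,4,5-trimethoxyphenoxy}-5-oxohex-2-enoate (keto enoate) | COC(=O)/C=C(/Oc1c(OC)cc(Oc2c(OC)cc(OC)cc2OC)cc1OC)CC(=O)COc1cc(OC)c(OC)c(OC)c1Oc1cc(OC)c(Oc2cc(OC)c(OC)c(OC)c2)c(OC)c1 | intermediate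
22 | dilithium dianion of 21 (deprotonated at chain C4 and C6, drawn as bis-enolate, geometry not defined) | [Li]OC(OC)=CC(Oc1c(OC)cc(Oc2c(OC)cc(OC)cc2OC)cc1OC)=CC(O[Li])=COc1cc(OC)c(OC)c(OC)c1Oc1cc(OC)c(Oc2cc(OC)c(OC)c(OC)c2)c(OC)c1 | intermediate (not isolated)
23 | dilithium resorcinolate of 24 | [Li]Oc1cc(Oc2c(OC)cc(Oc3c(OC)cc(OC)cc3OC)cc2OC)cc(O[Li])c1Oc1cc(OC)c(OC)c(OC)c1Oc1cc(OC)c(Oc2cc(OC)c(OC)c(OC)c2)c(OC)c1 | intermediate (not isolated)
24 | 2-{2-[3,5-dimethoxy-4-(3,4,5-trimethoxyphenoxy)phenoxy]-3,4,5-trimethoxyphenoxy}-5-[2,6-dimethoxy-4-(2,4,6-trimethoxyphenoxy)phenoxy]benzene-1,3-diol (hexamer diol, thirteen methyl ethers) | COc1cc(OC)c(Oc2cc(OC)c(Oc3cc(O)c(Oc4cc(OC)c(OC)c(OC)c4Oc4cc(OC)c(Oc5cc(OC)c(OC)c(OC)c5)c(OC)c4)c(O)c3)c(OC)c2)c(OC)c1 | intermediate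
25 | CNP0175585.0, 2-{2-[3,5-dihydroxy-4-(3,4,5-trihydroxyphenoxy)phenoxy]-3,4,5-trihydroxyphenoxy}-5-[2,6-dihydroxy-4-(2,4,6-trihydroxyphenoxy)phenoxy]benzene-1,3-diol | Oc1cc(O)c(Oc2cc(O)c(Oc3cc(O)c(Oc4cc(O)c(O)c(O)c4Oc4cc(O)c(Oc5cc(O)c(O)c(O)c5)c(O)c4)c(O)c3)c(O)c2)c(O)c1 | target

**Totals**

Total step count: 13. Longest linear sequence: 8 steps (steps 2, 3, 4, 5, 6, 11, 12, 13, from 3,4,5-trimethoxyphenol).

**Steps most likely to fail**

1. Step 12 (ring C closure). The chain enolate may acylate through oxygen and close a 2-pyranone, or the second deprotonation at C6 may not be reached, so that the chain decomposes by loss of aryloxide. Fallback: ring C is taken from a preformed arene, setting out from phenols 16 and 10 and returning at target 25. Commercial 2-bromo-1,3-dimethoxybenzene is borylated at its only unhindered C–H ([Ir(OMe)(cod)]2, 4,4'-di-tert-butyl-2,2'-bipyridine, B2pin2, THF, 80 °C) to 2-(4-bromo-3,5-dimethoxyphenyl)-4,4,5,5-tetramethyl-1,3,2-dioxaborolane F1. F1 is cleaved with NaIO4 and NH4OAc in aqueous acetone to (4-bromo-3,5-dimethoxyphenyl)boronic acid F2. Chan–Lam coupling of F2 with 16 (Cu(OAc)2, pyridine, O2) should give 2-bromo-5-[2,6-dimethoxy-4-(2,4,6-trimethoxyphenoxy)phenoxy]-1,3-dimethoxybenzene F3. Ullmann coupling of F3 with 10 (CuI, picolinic acid, K3PO4, DMSO, 110 °C) should give the pentadecamethyl ether of the target F4, which BBr3 converts into 25 as in step 13.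

2. Step 11 (γ-acylation). The dienolate may take a proton from the α-methylene of the bulky amide instead of adding to it, may react at its α-carbon, or the product may lactonise during work-up. Fallback: the C–C bond is made with a small acyl donor and the trimer is attached by O-alkylation, setting out from 18 and 10 and returning at 21. The dienolate of 18 (LiN(iPr)2, THF, −78 °C) is acylated with 2-chloro-N-methoxy-N-methylacetamide 11 to give methyl (E)-6-chloro-3-[2,6-dimethoxy-4-(2,4,6-trimethoxyphenoxy)phenoxy]-5-oxohex-2-enoate F5. Williamson etherification of F5 with phenol 10 (K2CO3, NaI, acetone, rt) should then give 21.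

3. Step 4 (Ullmann coupling of the hindered ring D phenol). Turnover may be slow with two electron-rich partners, with protodebromination of 3 and oxidative loss of 8 taking over. Fallback: the coupling mode is changed from aryl halide substitution to oxidative boronic acid coupling at room temperature, setting out from 3 and 8 and returning at 9. Bromine–lithium exchange on 3 (n-BuLi, THF, −78 °C), B(OiPr)3 and aqueous acid should give [3,5-dimethoxy-4-(3,4,5-trimethoxyphenoxy)phenyl]boronic acid F6. Chan–Lam coupling of F6 with 8 (Cu(OAc)2, pyridine, 4 Å MS, CH2Cl2, O2) should then give 9.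

**Further compounds**

F1 | step 12 | 2-(4-bromo-3,5-dimethoxyphenyl)-4,4,5,5-tetramethyl-1,3,2-dioxaborolane | COc1cc(B2OC(C)(C)C(C)(C)O2)cc(OC)c1Br
F2 | step 12 | (4-bromo-3,5-dimethoxyphenyl)boronic acid | COc1cc(B(O)O)cc(OC)c1Br
F3 | step 12 | 2-bromo-5-[2,6-dimethoxy-4-(2,4,6-trimethoxyphenoxy)phenoxy]-1,3-dimethoxybenzene | COc1cc(Oc2c(OC)cc(Oc3c(OC)cc(OC)cc3OC)cc2OC)cc(OC)c1Br
F4 | step 12 | pentadecamethyl ether of the target | COc1cc(OC)c(Oc2cc(OC)c(Oc3cc(OC)c(Oc4cc(OC)c(OC)c(OC)c4Oc4cc(OC)c(Oc5cc(OC)c(OC)c(OC)c5)c(OC)c4)c(OC)c3)c(OC)c2)c(OC)c1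
F5 | step 11 | methyl (E)-6-chloro-3-[2,6-dimethoxy-4-(2,4,6-trimethoxyphenoxy)phenoxy]-5-oxohex-2-enoate | COC(=O)/C=C(/Oc1c(OC)cc(Oc2c(OC)cc(OC)cc2OC)cc1OC)CC(=O)CCl
F6 | step 4 | [3,5-dimethoxy-4-(3,4,5-trimethoxyphenoxy)phenyl]boronic acid | COc1cc(B(O)O)cc(OC)c1Oc1cc(OC)c(OC)c(OC)c1
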